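**Strategy.** The route rests on cutting the C5–C10 and C8–C9 bonds of the decalin. The feature exploited is that ring B is a six-membered carbocycle fused to ring A through C5–C10, with the C11 formyl on C9 next to the methyl-bearing C10. The whole C15 skeleton can therefore be laid out as one chain, C11–C9–C10–C1–C2–C3–C4–C5–C6–C7–C8–C12. One catalytic asymmetric intramolecular Diels–Alder reaction of the C9=C10 enal onto the C5=C6–C7=C8 diene closes rings A and B and fixes the trans C5/C10 fusion. Its precursor is an open-chain (2E,8E,10E)-trienal made with every double-bond geometry defined. The C6 and C9 oxygens follow by α-face singlet-oxygen addition to the 6,8-diene.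

Key step: step 7

Assumption: atoms carry drimane numbers (ring A = C1–C5 and C10; ring B = C5–C10; C11 on C9; C12 on C8; C15 on C10; α is the face opposite the C10 methyl), and the catalyst antipode in step 7 is chosen from the usual binding model of N-protonated oxazaborolidines, its enantiomer being used should the sense of induction prove reversed.

Step 1
Reactants: 1 isobutyronitrile; 2 (5-chloropent-1-yn-1-yl)trimethylsilane
Product: 4 2,2-dimethyl-7-(trimethylsilyl)hept-6-ynenitrile, via lithiated isobutyronitrile 3 (not isolated)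
Conditions: LiN(i-Pr)2, THF, −78 °C; then 2, NaI (cat.), DMPU, −78 °C → rt
Reagents that add atoms: none
Why: SN2 alkylation of the tertiary α-cyano carbanion by the primary halide should build quaternary C4 with both methyl groups, the silyl cap keeping the acidic alkyne C–H from quenching the anion.

Step 2
Reactants: 4 2,2-dimethyl-7-(trimethylsilyl)hept-6-ynenitrile
Product: 6 2,2-dimethyl-7-(trimethylsilyl)hept-6-ynal, via aluminium aldimine 5 (not isolated)
Conditions: i-Bu2AlH, CH2Cl2, −78 → 0 °C; then 1 M HCl, 0 °C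
Reagents that add atoms: water, O
Why: Partial nitrile reduction by a single hydride transfer stops at the N-aluminated aldimine, which hydrolyses on work-up to the neopentyl aldehyde (future C5) without touching the silyl alkyne.

Step 3
Reactants: 6 2,2-dimethyl-7-(trimethylsilyl)hept-6-ynal
Product: 7 [(7E)-8-iodo-6,6-dimethyloct-7-en-1-yn-1-yl]trimethylsilane
Conditions: CHI3, CrCl2, THF, 0 °C → rt
Reagents that add atoms: iodoform, IC(I)I
Why: Takai iodo-olefination through the geminal dichromium carbenoid should give the E-vinyl iodide (C5=C6), the quaternary neighbour reinforcing the intrinsic E preference.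

Step 4
Reactants: 7 [(7E)-8-iodo-6,6-dimethyloct-7-en-1-yn-1-yl]trimethylsilane; 8 4,4,5,5-tetramethyl-2-[(1E)-prop-1-en-1-yl]-1,3,2-dioxaborolane
Product: 10 (7E,9E)-6,6-dimethylundeca-7,9-dien-1-yne, via TMS dienyne 9 (not isolated)
Conditions: Pd(PPh3)4 (cat.), K3PO4, THF/H2O, 50 °C; then K2CO3, MeOH, rt
Reagents that add atoms: none
Why: Suzuki–Miyaura coupling joins two geometrically pure sp2 partners with retention at both, giving the (E,E)-diene C5=C6–C7=C8 with its C12 methyl, and base-mediated methanolysis of the C–Si bond in the same pot frees the terminal alkyne.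

Step 5
Reactants: 10 (7E,9E)-6,6-dimethylundeca-7,9-dien-1-yne
Product: 13 (2E,8E,10E)-3,7,7-trimethyldodeca-2,8,10-trien-1-ol, via alkenyldimethylalane 11 (not isolated), via lithium alkenylaluminate 12 (not isolated)
Conditions: AlMe3, Cp2ZrCl2 (cat.), CH2Cl2, 0 °C → rt; evaporate; then n-BuLi, THF, −78 °C; then (CH2O)n, −78 °C → rt
Reagents that add atoms: trimethylaluminium, C[Al](C)C; formaldehyde (from paraformaldehyde), C=O
Why: Zirconium-catalysed syn-carboalumination of the terminal alkyne (Negishi carboalumination) places methyl on the internal carbon (C10) and aluminium on the terminal one (C9), and hydroxymethylation of the aluminate with retention fixes the 2E geometry; the remote internal diene is not a substrate.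

Step 6
Reactants: 13 (2E,8E,10E)-3,7,7-trimethyldodeca-2,8,10-trien-1-ol
Product: 14 (2E,8E,10E)-3,7,7-trimethyldodeca-2,8,10-trienal
Conditions: MnO2, CH2Cl2, rt
Reagents that add atoms: none
Why: Heterogeneous allylic alcohol oxidation by MnO2 is neutral and selective, so the E geometry of the C9=C10 enal should be kept.

Step 7
Reactants: 14 (2E,8E,10E)-3,7,7-trimethyldodeca-2,8,10-trienal
Product: 15 (5S,8S,9S,10S)-drim-6-en-11-al (5α-H; 8β-CH3; 9β-CHO; 10β-CH3)
Conditions: (R)-1-(2-methylphenyl)-3,3-diphenyltetrahydro-1H,3H-pyrrolo[1,2-c][1,3,2]oxazaborole (20 mol%), HNTf2 (18 mol%), CH2Cl2, −40 → 0 °C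
Reagents that add atoms: none
Why: The N-protonated oxazaborolidine binds the formyl oxygen of 14 as a chiral Lewis acid, lowers the LUMO of the C9=C10 enal and lets it add in a concerted suprafacial [4+2] to the tethered C5=C6–C7=C8 diene, the closest known reaction type being the oxazaborolidinium-catalysed intramolecular Diels–Alder reaction of 2,8,10-trienals to trans-decalins. Ring A closes through the C5–C10 bond with the four-carbon tether C1–C4 folded chair-like between dienophile and diene terminus, and ring B is the new cyclohexene itself, closed by the C5–C10 and C8–C9 bonds. The trans relationship of C5 and C10 with an axial C10 methyl comes from the endo transition state of the (E)-enal, in which formyl and C10 methyl sit under the diene and the tether is exo; C9 (β-formyl, cis to the C10 methyl) copies the enal geometry and C8 (β-methyl) copies the (E,E)-diene geometry. The absolute configuration of all four centres is set by the catalyst, whose aryl group covers one face of the bound s-trans enal so that the diene reaches the C9 Si/C10 Re face. The step needs endo over exo selectivity and enal-face selectivity: the first is secured by Lewis-acid activation of a terminally activated (E)-dienophile, the second by two-point binding (B–O bond plus formyl C–H···O contact), while the C4 gem-dimethyl group favours the folded chain (Thorpe–Ingold effect) and the absence of a free amine keeps the enal geometry from scrambling.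

Step 8
Reactants: 15 (5S,8S,9S,10S)-drim-6-en-11-al
Product: 16 11-(trimethylsilyloxy)drima-6,9(11)-diene (5α-H; 8β-CH3; 10β-CH3; either enol ether geometry)
Conditions: TMSOTf, Et3N, CH2Cl2, 0 °C → rt
Reagents that add atoms: trimethylsilyl trifluoromethanesulfonate, C[Si](C)(C)OS(=O)(=O)C(F)(F)F
Why: Soft enolisation and O-silylation of the aldehyde gives the enol silane, deliberately removing the C9 stereocentre while C5, C8 and C10 are untouched.

Step 9
Reactants: 16 11-(trimethylsilyloxy)drima-6,9(11)-diene
Product: 17 (5S,10S)-drima-6,8-dien-11-al (5α-H; 10β-CH3)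
Conditions: Pd(OAc)2 (1.1 equiv), MeCN, rt
Reagents that add atoms: none
Why: Saegusa–Ito dehydrogenation: silicon-to-palladium exchange gives a palladium enolate at C9, and syn β-hydride elimination of H8, the only β-hydrogen and cis to the open α face, should give the homoannular dienal and erase C8.

Step 10
Reactants: 17 (5S,10S)-drima-6,8-dien-11-al
Product: 18 (5S,10S)-drima-6,8-dien-11-ol
Conditions: NaBH4, CeCl3·7H2O, MeOH, 0 °C
Reagents that add atoms: none
Why: Luche 1,2-reduction of the dienal carbonyl makes the diene electron-rich for the coming cycloaddition and creates no stereocentre.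

Step 11
Reactants: 18 (5S,10S)-drima-6,8-dien-11-ol
Product: 19 11-(tert-butyldimethylsilyloxy)drima-6,8-diene (5α-H; 10β-CH3)
Conditions: TBSCl, imidazole, DMF, rt
Reagents that add atoms: tert-butyldimethylsilyl chloride, CC(C)(C)[Si](C)(C)Cl
Why: Standard silylation of the primary alcohol keeps C11 distinct from the two hydroxyls generated next.

Step 12
Reactants: 19 11-(tert-butyldimethylsilyloxy)drima-6,8-diene
Product: 20 11-(tert-butyldimethylsilyloxy)-6α,9α-epidioxydrim-7-ene
Conditions: O2, tetraphenylporphyrin (cat.), visible light, CH2Cl2, −20 °C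
Reagents that add atoms: dioxygen, O=O
Why: [4+2] cycloaddition of singlet oxygen to the cisoid 6,8-diene, as with steroidal 5,7-dienes; the axial 4β- and 10β-methyl groups block the β face, so both C–O bonds (C6 and C9) should form on the α face and the alkene lands at C7=C8.

Step 13
Reactants: 20 11-(tert-butyldimethylsilyloxy)-6α,9α-epidioxydrim-7-ene
Product: 21 11-(tert-butyldimethylsilyloxy)drim-7-ene-6α,9α-diol
Conditions: thiourea, MeOH, rt
Reagents that add atoms: none
Why: Reductive O–O cleavage of the bicyclic peroxide by thiourea leaves both C–O bonds intact, so the cis-6α,9α-diol keeps the configuration set in step 12, and no base is present to trigger a Kornblum–DeLaMare rearrangement.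

Step 14
Reactants: 21 11-(tert-butyldimethylsilyloxy)drim-7-ene-6α,9α-diol; 22 (2E,4E,6E)-octa-2,4,6-trienoic acid
Product: 24 11-(tert-butyldimethylsilyloxy)-9α-hydroxydrim-7-en-6α-yl (2E,4E,6E)-octa-2,4,6-trienoate, via mixed anhydride 23 (not isolated)
Conditions: 22, 2,4,6-trichlorobenzoyl chloride, Et3N, THF, rt; then 21, DMAP, toluene, rt
Reagents that add atoms: none
Why: Yamaguchi esterification: the mixed anhydride acylates the secondary allylic 6α-hydroxyl under DMAP catalysis with retention at C6, the tertiary 9α-hydroxyl being too hindered to compete.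

Step 15
Reactants: 24 11-(tert-butyldimethylsilyloxy)-9α-hydroxydrim-7-en-6α-yl (2E,4E,6E)-octa-2,4,6-trienoate
Product: 25 9α,11-dihydroxydrim-7-en-6α-yl (2E,4E,6E)-octa-2,4,6-trienoate
Conditions: HF·pyridine, pyridine, THF, 0 °C → rt
Reagents that add atoms: none
Why: Fluoride-driven cleavage of the primary silyl ether under buffered, non-basic conditions should spare the trienoate ester and both allylic C–O bonds.

Step 16
Reactants: 25 9α,11-dihydroxydrim-7-en-6α-yl (2E,4E,6E)-octa-2,4,6-trienoate
Product: 26 (5S,6S,9R,10S)-9-hydroxy-11-oxodrim-7-en-6-yl (2E,4E,6E)-octa-2,4,6-trienoate (target; 5α-H; 6α-acyloxy; 9α-OH; 9β-CHO; 10β-CH3)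
Conditions: SO3·pyridine, DMSO, i-Pr2NEt, CH2Cl2, 0 °C
Reagents that add atoms: none
Why: Parikh–Doering oxidation converts the primary C11 alcohol to the aldehyde without glycol cleavage, and quaternary C9 cannot epimerise.

**Compound list**

1 | isobutyronitrile | CC(C)C#N | starting material
2 | (5-chloropent-1-yn-1-yl)trimethylsilane | C[Si](C)(C)C#CCCCCl | starting material
3 | lithiated isobutyronitrile (2-cyanopropan-2-yllithium) | [Li+].C[C-](C)C#N | intermediate
4 | 2,2-dimethyl-7-(trimethylsilyl)hept-6-ynenitrile | C[Si](C)(C)C#CCCCC(C)(C)C#N | intermediate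
5 | N-[bis(2-methylpropyl)alumanyl]-2,2-dimethyl-7-(trimethylsilyl)hept-6-yn-1-imine | C[Si](C)(C)C#CCCCC(C)(C)C=N[Al](CC(C)C)CC(C)C | intermediate
6 | 2,2-dimethyl-7-(trimethylsilyl)hept-6-ynal | C[Si](C)(C)C#CCCCC(C)(C)C=O | intermediate
7 | [(7E)-8-iodo-6,6-dimethyloct-7-en-1-yn-1-yl]trimethylsilane | C[Si](C)(C)C#CCCCC(C)(C)/C=C/I | intermediate
8 | 4,4,5,5-tetramethyl-2-[(1E)-prop-1-en-1-yl]-1,3,2-dioxaborolane | C/C=C/B1OC(C)(C)C(C)(C)O1 | starting material
9 | [(7E,9E)-6,6-dimethylundeca-7,9-dien-1-yn-1-yl]trimethylsilane | C[Si](C)(C)C#CCCCC(C)(C)/C=C/C=C/C | intermediate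
10 | (7E,9E)-6,6-dimethylundeca-7,9-dien-1-yne | C#CCCCC(C)(C)/C=C/C=C/C | intermediate
11 | dimethyl[(1E,7E,9E)-2,6,6-trimethylundeca-1,7,9-trien-1-yl]alumane | C[Al](C)/C=C(\C)CCCC(C)(C)/C=C/C=C/C | intermediate
12 | lithium butyldimethyl[(1E,7E,9E)-2,6,6-trimethylundeca-1,7,9-trien-1-yl]aluminate | [Li+].CCCC[Al-](C)(C)/C=C(\C)CCCC(C)(C)/C=C/C=C/C | intermediate
13 | (2E,8E,10E)-3,7,7-trimethyldodeca-2,8,10-trien-1-ol | OC/C=C(\C)CCCC(C)(C)/C=C/C=C/C | intermediate
14 | (2E,8E,10E)-3,7,7-trimethyldodeca-2,8,10-trienal | O=C/C=C(\C)CCCC(C)(C)/C=C/C=C/C | intermediate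
15 | (5S,8S,9S,10S)-drim-6-en-11-al (5α-H, 8β-methyl, 9β-formyl, 10β-methyl) | C1=C[C@H](C)[C@H](C=O)[C@@]2(C)CCCC(C)(C)[C@H]12 | intermediate
16 | 11-(trimethylsilyloxy)drima-6,9(11)-diene (5α-H, 8β-methyl, 10β-methyl; enol ether geometry not defined) | C1=C[C@H](C)C(=CO[Si](C)(C)C)[C@@]2(C)CCCC(C)(C)[C@H]12 | intermediate
17 | (5S,10S)-drima-6,8-dien-11-al | C1=CC(C)=C(C=O)[C@@]2(C)CCCC(C)(C)[C@H]12 | intermediate
18 | (5S,10S)-drima-6,8-dien-11-ol | C1=CC(C)=C(CO)[C@@]2(C)CCCC(C)(C)[C@H]12 | intermediate
19 | 11-(tert-butyldimethylsilyloxy)drima-6,8-diene | C1=CC(C)=C(CO[Si](C)(C)C(C)(C)C)[C@@]2(C)CCCC(C)(C)[C@H]12 | intermediate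
20 | 11-(tert-butyldimethylsilyloxy)-6α,9α-epidioxydrim-7-ene | O3[C@H]1C=C(C)[C@](O3)(CO[Si](C)(C)C(C)(C)C)[C@@]2(C)CCCC(C)(C)[C@H]12 | intermediate
21 | 11-(tert-butyldimethylsilyloxy)drim-7-ene-6α,9α-diol | O[C@H]1C=C(C)[C@](O)(CO[Si](C)(C)C(C)(C)C)[C@@]2(C)CCCC(C)(C)[C@H]12 | intermediate
22 | (2E,4E,6E)-octa-2,4,6-trienoic acid | C/C=C/C=C/C=C/C(=O)O | starting material
23 | (2E,4E,6E)-octa-2,4,6-trienoic 2,4,6-trichlorobenzoic anhydride | C/C=C/C=C/C=C/C(=O)OC(=O)c1c(Cl)cc(Cl)cc1Cl | intermediate
24 | 11-(tert-butyldimethylsilyloxy)-9α-hydroxydrim-7-en-6α-yl (2E,4E,6E)-octa-2,4,6-trienoate | C/C=C/C=C/C=C/C(=O)O[C@H]1C=C(C)[C@](O)(CO[Si](C)(C)C(C)(C)C)[C@@]2(C)CCCC(C)(C)[C@H]12 | intermediate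
25 | 9α,11-dihydroxydrim-7-en-6α-yl (2E,4E,6E)-octa-2,4,6-trienoate | C/C=C/C=C/C=C/C(=O)O[C@H]1C=C(C)[C@](O)(CO)[C@@]2(C)CCCC(C)(C)[C@H]12 | intermediate
26 | (5S,6S,9R,10S)-9-hydroxy-11-oxodrim-7-en-6-yl (2E,4E,6E)-octa-2,4,6-trienoate | C/C=C/C=C/C=C/C(=O)O[C@H]1C=C(C)[C@](O)(C=O)[C@@]2(C)CCCC(C)(C)[C@H]12 | target

**Step count and risks**

Total steps: 16. Longest linear sequence: 16 steps (1 to 26); acid 22 enters at step 14.

Steps most likely to fail:

1. Step 7. The β,β-disubstituted enal may bind the catalyst weakly, and the C5–C10 bond must form between a carbon next to quaternary C4 and a carbon that becomes quaternary. Turnover could therefore be slow, and an unselective background or exo pathway could erode face and endo selectivity. The fallback replaces catalyst control by auxiliary control and sets out from 14.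
   - Pinnick oxidation (NaClO2, NaH2PO4, 2-methylbut-2-ene, t-BuOH/H2O) should give (2E,8E,10E)-3,7,7-trimethyldodeca-2,8,10-trienoic acid F1.
   - Its pivaloyl mixed anhydride is coupled with (4S)-4-benzyl-1,3-oxazolidin-2-one (Et3N, LiCl, THF) to give (4S)-4-benzyl-3-[(2E,8E,10E)-3,7,7-trimethyldodeca-2,8,10-trienoyl]-1,3-oxazolidin-2-one F2.
   - Me2AlCl (CH2Cl2, −30 °C) promotes the same intramolecular Diels–Alder reaction through the chelated s-cis imide; its benzyl group shields one face, so the C9 Si face is attacked and (4S)-4-benzyl-3-[(5S,8S,9S,10S)-drim-6-en-11-oyl]-1,3-oxazolidin-2-one F3 should result.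
   - LiBH4 (THF, MeOH, 0 °C) removes the auxiliary to give (5S,8S,9S,10S)-drim-6-en-11-ol F4, and Parikh–Doering oxidation brings the material back to the route at 15.

2. Step 12. Ene-type hydroperoxidation at the tetrasubstituted C8=C9 bond (allylic hydrogens on C12 and C11) may compete with the [4+2] mode. The fallback is a stepwise 1,4-oxygenation and sets out from 19.
   - mCPBA (NaHCO3, CH2Cl2, −20 °C) should epoxidise the more electron-rich C8=C9 bond from the open α face to give 11-(tert-butyldimethylsilyloxy)-8α,9α-epoxydrim-6-ene F5.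
   - Pd(PPh3)4 (cat.) with acid 22 in THF then opens the vinyl epoxide through a C6–C7–C8 π-allyl complex formed with inversion and attacked by the carboxylate at C6 with a second inversion (net cis-1,4-addition). This gives the 6α-ester with free 9α-hydroxyl and comes back to the route at 24, bypassing steps 13 and 14.

3. Step 9. Silicon-to-palladium exchange at the congested C9 may be slow, so that the enol silane hydrolyses back to 15 before dehydrogenation. The fallback is a selenoxide elimination and sets out from 16.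
   - PhSeCl (CH2Cl2, −78 °C) should selenenylate C9 from the α face to give 9α-(phenylselanyl)drim-6-en-11-al F6.
   - H2O2 (pyridine, CH2Cl2, 0 °C) oxidises selenium, and syn elimination of the selenoxide with the cis H8 comes back to the route at 17.

Further compounds
F1 | step 7 | (2E,8E,10E)-3,7,7-trimethyldodeca-2,8,10-trienoic acid | OC(=O)/C=C(\C)CCCC(C)(C)/C=C/C=C/C
F2 | step 7 | (4S)-4-benzyl-3-[(2E,8E,10E)-3,7,7-trimethyldodeca-2,8,10-trienoyl]-1,3-oxazolidin-2-one | O=C(/C=C(\C)CCCC(C)(C)/C=C/C=C/C)N1[C@@H](Cc2ccccc2)COC1=O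
F3 | step 7 | (4S)-4-benzyl-3-[(5S,8S,9S,10S)-drim-6-en-11-oyl]-1,3-oxazolidin-2-one | C1=C[C@H](C)[C@H](C(=O)N3[C@@H](Cc4ccccc4)COC3=O)[C@@]2(C)CCCC(C)(C)[C@H]12
F4 | step 7 | (5S,8S,9S,10S)-drim-6-en-11-ol | C1=C[C@H](C)[C@H](CO)[C@@]2(C)CCCC(C)(C)[C@H]12
F5 | step 12 | 11-(tert-butyldimethylsilyloxy)-8α,9α-epoxydrim-6-ene | C1=C[C@@]3(C)O[C@@]3(CO[Si](C)(C)C(C)(C)C)[C@@]2(C)CCCC(C)(C)[C@H]12
F6 | step 9 | 9α-(phenylselanyl)drim-6-en-11-al | C1=C[C@H](C)[C@@](C=O)([Se]c3ccccc3)[C@@]2(C)CCCC(C)(C)[C@H]12
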